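Assumption: the target, 3-henicosyl-5-methoxy-2-methyl-1,4-benzoquinone (C29H50O3), has no stereocentre, so it is one achiral compound and no stereocontrol is needed.

**Retrosynthetic overview**
- Quinone 16 comes from para-oxygenation of phenol 15; no ring is built, the benzene ring is bought as isocreosol and turned into the quinone last.
- The henicosyl chain of 15 comes from enone 11 by saturating C1'=C2', deoxygenating the C3' ketone and removing the MOM group.
- Key disconnection: the C1'–C2' bond of 11, made by a crossed aldol condensation of aryl aldehyde 9 with the methyl group of icosan-2-one 5.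
- Aldehyde 9 comes from ortho-formylation of isocreosol 6 and MOM protection; ketone 5 comes from octadecyl Grignard and Weinreb acetamide 2.

**Route**

Step 1
Reactants: 1 1-bromooctadecane; 2 N-methoxy-N-methylacetamide
Product: 5 icosan-2-one, via octadecylmagnesium bromide 3 (not isolated), via Weinreb magnesium chelate 4 (not isolated)
Conditions: Mg, cat. I2, THF, reflux; then 2, THF, 0 °C → rt; 1 M HCl
Reagents that add atoms: none
Why: Grignard formation followed by Weinreb ketone synthesis, where the stable five-membered Mg chelate 4 stops the addition at the ketone stage.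

Step 2
Reactants: 6 2-methoxy-5-methylphenol (isocreosol)
Product: 8 2-hydroxy-3-methoxy-6-methylbenzaldehyde, via salicyl alcohol magnesium salt 7 (not isolated)
Conditions: MgCl2, Et3N, (CH2O)n, MeCN, reflux; 1 M HCl
Reagents that add atoms: paraformaldehyde (formaldehyde source), C=O
Why: Casnati–Skattebøl ortho-formylation, in which the magnesium phenoxide delivers formaldehyde to the only free ortho position (C6) and a second formaldehyde oxidises the benzylic alkoxide by hydride transfer.

Step 3
Reactants: 8 2-hydroxy-3-methoxy-6-methylbenzaldehyde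
Product: 9 3-methoxy-2-(methoxymethoxy)-6-methylbenzaldehyde
Conditions: MOMCl, iPr2NEt, CH2Cl2, 0 °C → rt
Reagents that add atoms: chloromethyl methyl ether (MOMCl), COCCl
Why: O-alkylation (MOM acetal protection) masks the acidic phenol so that the aldehyde stays electrophilic and the base in step 4 is not consumed.

Step 4
Reactants: 9 3-methoxy-2-(methoxymethoxy)-6-methylbenzaldehyde; 5 icosan-2-one
Product: 11 (E)-1-[3-methoxy-2-(methoxymethoxy)-6-methylphenyl]henicos-1-en-3-one, via aldol adduct 10 (not isolated)
Conditions: KOH, EtOH/THF, 45 °C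
Reagents that add atoms: none
Why: Claisen–Schmidt crossed aldol condensation, where the non-enolisable aldehyde accepts the methyl-side enolate of the ketone and E1cB dehydration drives the equilibrium to the thermodynamically favoured (E)-enone (the racemic carbinol of 10 is lost).

Step 5
Reactants: 11 (E)-1-[3-methoxy-2-(methoxymethoxy)-6-methylphenyl]henicos-1-en-3-one
Product: 12 1-[3-methoxy-2-(methoxymethoxy)-6-methylphenyl]henicosan-3-one
Conditions: H2 (1 atm), 10% Pd/C, EtOAc/THF, rt
Reagents that add atoms: none
Why: Catalytic hydrogenation saturates the conjugated C=C chemoselectively, since the ketone is not benzylic and the MOM acetal and aryl ethers are inert to Pd/H2.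

Step 6
Reactants: 12 1-[3-methoxy-2-(methoxymethoxy)-6-methylphenyl]henicosan-3-one
Product: 14 2-henicosyl-4-methoxy-3-(methoxymethoxy)-1-methylbenzene, via hydrazone 13 (not isolated)
Conditions: N2H4·H2O, KOH, diethylene glycol, 130 °C, then 200 °C
Reagents that add atoms: none
Why: Wolff–Kishner reduction (Huang-Minlon procedure) turns the dialkyl ketone into CH2 through its hydrazone with loss of N2, under basic conditions that the acetal and methyl ether tolerate.

Step 7
Reactants: 14 2-henicosyl-4-methoxy-3-(methoxymethoxy)-1-methylbenzene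
Product: 15 2-henicosyl-6-methoxy-3-methylphenol
Conditions: conc. HCl (cat.), MeOH/THF, 55 °C
Reagents that add atoms: none
Why: Acid-catalysed acetal exchange (MOM cleavage) frees the phenol while the aryl methyl ether is untouched.

Step 8
Reactants: 15 2-henicosyl-6-methoxy-3-methylphenol
Product: 16 3-henicosyl-5-methoxy-2-methylcyclohexa-2,5-diene-1,4-dione (target)
Conditions: O2 (1 atm), salcomine (15 mol%), DMF/CH2Cl2, rt
Reagents that add atoms: dioxygen, O=O
Why: Co(salen)-catalysed phenol oxygenation places oxygen at the free para position (both ortho positions are blocked) and gives the p-quinone, as in the 2,3,6-trimethylphenol to trimethylbenzoquinone oxidation.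

**Compound list**
1 | 1-bromooctadecane | CCCCCCCCCCCCCCCCCCBr | starting material
2 | N-methoxy-N-methylacetamide | CC(=O)N(C)OC | starting material
3 | octadecylmagnesium bromide | CCCCCCCCCCCCCCCCCC[Mg]Br | intermediate (not isolated)
4 | bromomagnesium 2-[methoxy(methyl)amino]icosan-2-olate (Weinreb chelate) | CCCCCCCCCCCCCCCCCCC(C)(O[Mg]Br)N(C)OC | intermediate (not isolated)
5 | icosan-2-one | CCCCCCCCCCCCCCCCCCC(C)=O | intermediate
6 | 2-methoxy-5-methylphenol (isocreosol) | COc1ccc(C)cc1O | starting material
7 | 2-(hydroxymethyl)-6-methoxy-3-methylphenol (present as its magnesium salt) | COc1ccc(C)c(CO)c1O | intermediate (not isolated)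
8 | 2-hydroxy-3-methoxy-6-methylbenzaldehyde | COc1ccc(C)c(C=O)c1O | intermediate
9 | 3-methoxy-2-(methoxymethoxy)-6-methylbenzaldehyde | COCOc1c(OC)ccc(C)c1C=O | intermediate
10 | 1-hydroxy-1-[3-methoxy-2-(methoxymethoxy)-6-methylphenyl]henicosan-3-one (racemic) | CCCCCCCCCCCCCCCCCCC(=O)CC(O)c1c(C)ccc(OC)c1OCOC | intermediate (not isolated)
11 | (E)-1-[3-methoxy-2-(methoxymethoxy)-6-methylphenyl]henicos-1-en-3-one | CCCCCCCCCCCCCCCCCCC(=O)/C=C/c1c(C)ccc(OC)c1OCOC | intermediate
12 | 1-[3-methoxy-2-(methoxymethoxy)-6-methylphenyl]henicosan-3-one | CCCCCCCCCCCCCCCCCCC(=O)CCc1c(C)ccc(OC)c1OCOC | intermediate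
13 | hydrazone of 12 | CCCCCCCCCCCCCCCCCCC(=NN)CCc1c(C)ccc(OC)c1OCOC | intermediate (not isolated)
14 | 2-henicosyl-4-methoxy-3-(methoxymethoxy)-1-methylbenzene | CCCCCCCCCCCCCCCCCCCCCc1c(C)ccc(OC)c1OCOC | intermediate
15 | 2-henicosyl-6-methoxy-3-methylphenol | CCCCCCCCCCCCCCCCCCCCCc1c(C)ccc(OC)c1O | intermediate
16 | 3-henicosyl-5-methoxy-2-methylcyclohexa-2,5-diene-1,4-dione | CCCCCCCCCCCCCCCCCCCCCC1=C(C)C(=O)C=C(OC)C1=O | target

**Totals**
Total step count: 8. Longest linear sequence: 7 steps (6 → 8 → 9 → 11 → 12 → 14 → 15 → 16, steps 2–8); step 1 is the side branch that supplies ketone 5.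

**Three steps most likely to fail, with fallbacks**

Step 2, the ortho-formylation, must take place at a carbon flanked by OH and CH3 and may stall or stop at the benzylic alcohol. The fallback sets out from 6 and comes back to the route at 9. Isocreosol is O-allylated (allyl bromide, K2CO3, acetone, reflux) to 2-(allyloxy)-1-methoxy-4-methylbenzene F1. Aromatic Claisen rearrangement (PhNEt2, 195 °C) can only deliver the allyl group to the one free ortho carbon and gives 2-allyl-6-methoxy-3-methylphenol F2. The phenol is protected (MOMCl, iPr2NEt, CH2Cl2) as 2-allyl-4-methoxy-3-(methoxymethoxy)-1-methylbenzene F3. The double bond is moved into conjugation (KOtBu, DMSO, 50 °C) to give 1-methoxy-2-(methoxymethoxy)-4-methyl-3-[(E)-prop-1-en-1-yl]benzene F4. Ozonolysis (O3, CH2Cl2/MeOH, −78 °C; Me2S) then gives aldehyde 9.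

Step 4, the base-mediated condensation, may suffer from slow attack on the di-ortho-substituted aldehyde, some methylene-side enolisation and ketone self-condensation. The fallback sets out from 5 (with 9 as partner) and comes back at 11. It replaces the equilibrium condensation by a stepwise, kinetically controlled directed aldol. Ketone 5 is deprotonated at the methyl group (LDA, THF, −78 °C) to lithium icos-1-en-2-olate F5, which adds irreversibly to 9 at −78 °C. The β-hydroxy ketone 10 is isolated this time and converted (MsCl, Et3N, CH2Cl2, 0 °C) into 1-[3-methoxy-2-(methoxymethoxy)-6-methylphenyl]-3-oxohenicosyl methanesulfonate F6. DBU then eliminates it to the (E)-enone 11.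

Step 6, the Wolff–Kishner reduction, may give azine, dissolve the waxy substrate poorly in glycol, or partly cleave the ethers at 200 °C. Any MOM loss only delivers 15 early. The fallback sets out from 12 and comes back at 14 by radical deoxygenation of the alcohol. NaBH4 (MeOH/THF, 0 °C) gives 1-[3-methoxy-2-(methoxymethoxy)-6-methylphenyl]henicosan-3-ol F7 (racemic). NaH, CS2, then MeI (THF) gives O-{1-[3-methoxy-2-(methoxymethoxy)-6-methylphenyl]henicosan-3-yl} S-methyl carbonodithioate F8 (racemic). Barton–McCombie reduction (Bu3SnH, AIBN, toluene, 110 °C) gives 14.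

**Further compounds**
F1 | step 2 | 2-(allyloxy)-1-methoxy-4-methylbenzene | COc1ccc(C)cc1OCC=C
F2 | step 2 | 2-allyl-6-methoxy-3-methylphenol | COc1ccc(C)c(CC=C)c1O
F3 | step 2 | 2-allyl-4-methoxy-3-(methoxymethoxy)-1-methylbenzene | COCOc1c(OC)ccc(C)c1CC=C
F4 | step 2 | 1-methoxy-2-(methoxymethoxy)-4-methyl-3-[(E)-prop-1-en-1-yl]benzene | COCOc1c(OC)ccc(C)c1/C=C/C
F5 | step 4 | lithium icos-1-en-2-olate | C=C([O-])CCCCCCCCCCCCCCCCCC.[Li+]
F6 | step 4 | 1-[3-methoxy-2-(methoxymethoxy)-6-methylphenyl]-3-oxohenicosyl methanesulfonate (racemic) | CCCCCCCCCCCCCCCCCCC(=O)CC(OS(C)(=O)=O)c1c(C)ccc(OC)c1OCOC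
F7 | step 6 | 1-[3-methoxy-2-(methoxymethoxy)-6-methylphenyl]henicosan-3-ol (racemic) | CCCCCCCCCCCCCCCCCCC(O)CCc1c(C)ccc(OC)c1OCOC
F8 | step 6 | O-{1-[3-methoxy-2-(methoxymethoxy)-6-methylphenyl]henicosan-3-yl} S-methyl carbonodithioate (racemic) | CCCCCCCCCCCCCCCCCCC(OC(=S)SC)CCc1c(C)ccc(OC)c1OCOC
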